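Cuts, in bicyclo[3.1.0]hexane numbering (C1 methyl-bearing bridgehead, C2 aryl/methyl carbon, C3 and C4 CH2, C5 CH bridgehead, C6 cyclopropane CH2): first the two C–Br bonds, then C5–C6 after a ketone is placed at C4, and last C2–C3 and C1–C5 together.
Enabling feature: the benzene ring, the phenol oxygen, C6, C1 with its methyl and C2 with its methyl correspond one-to-one to the two rings of 3,4,7-trimethylcoumarin (coumarin C2 = C6, C3 = C1, C4 = C2). Aryl and C6 lie on the same face of the five-membered ring in the target, so an O–C6 link fits a cis-fused lactone.
The remaining unit C3–C4–C5 is a trimethylenemethane, so a (3+2) annulation across the coumarin C3=C4 bond builds the cyclopentane in one step.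
Ring order forward: pyranone (Pechmann), cyclopentane (palladium trimethylenemethane annulation), reductive opening of the lactone, cyclopropane (C5 enolate displaces a C6 mesylate), then C4 deoxygenation, O-demethylation and double bromination.
Stereochemistry: a chiral phosphoramidite on palladium selects the coumarin face (absolute configuration, C2). Suprafacial bridging ties C1 to C2 (methyls cis), and C5 follows from C1 because the three-membered ring can only be cis-fused. No later step can invert these centres.
Key step: step 2

Assumption: the sense of asymmetric induction on this untested acceptor cannot be predicted, so the ligand antipode that furnishes the (3aS,9bS) series is to be used, and a first run shows which one that is.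

Step 1
Reactants: 1 m-cresol; 2 ethyl 2-methylacetoacetate
Product: 3 3,4,7-trimethylcoumarin
Conditions: conc. H2SO4, 0 °C → rt
Reagents that add atoms: none
Why: Pechmann condensation: in strong acid the keto ester is transferred to the phenol oxygen, its ketone carbon attacks the ring ortho to oxygen at the position para to the methyl group (the site between OH and CH3 is more crowded) and water is lost, a sequence long established for m-cresol and 2-alkylacetoacetates that should give the 7-methyl isomer.

Step 2
Reactants: 3 3,4,7-trimethylcoumarin; 4 2-[(trimethylsilyl)methyl]allyl acetate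
Product: 5 (3aS,9bS)-3a,7,9b-trimethyl-2-methylidene-2,3,3a,9b-tetrahydrocyclopenta[c]chromen-4(1H)-one (cis-fused, both angular methyl groups on the same face)
Conditions: CpPd(η3-C3H5) (10 mol %), L* (22 mol %, antipode giving the (3aS,9bS)-lactone), Al(OC6H3-2,6-Ph2)3 (30 mol %, preformed), 4 (3 equiv, slow addition), toluene, 50 °C; L* = phosphoramidite from BINOL and trans-2,5-di(2-naphthyl)pyrrolidine of like configuration
Reagents that add atoms: none
Why: Proposed new method: zerovalent palladium ionises 4, the acetate takes off the silyl group, and the carbanionic CH2 of the palladium-bound trimethylenemethane zwitterion adds to coumarin C4 (new bond C9b–C1 of 5, target C2–C3), an attack that the aluminium phenoxide should speed up by binding the lactone carbonyl oxygen while its aryl pocket screens the carbonyl carbon. The aluminium enolate then attacks through coumarin C3 one terminus of the tethered cationic π-allylpalladium unit on the side away from the metal (new bond C3a–C3 of 5, target C1–C5), which closes the cyclopentane in a five-membered closure that counts as 5-exo-tet on the σ-allyl form, palladium being the exocyclic leaving group. The closest known reaction type is the enantioselective palladium trimethylenemethane (3+2) cycloaddition to coumarins with an extra acceptor at C3 and to trisubstituted or β,β-disubstituted acceptors; a tetrasubstituted alkene activated by a single lactone carbonyl and the aluminium co-catalyst have not been shown, hence the label. C9b is set in the conjugate addition, where the chiral phosphoramidite on palladium tells apart the two faces of the flat, achiral coumarin, and C3a is set by C9b, because the three-carbon bridge can reach only the face from which it was delivered, so that only the cis-fused ring with both methyl groups on the same side can form. The step needs 1,4- over 1,2-addition, C- over O-allylation, retention of the alkene geometry between the two bond formations and turnover of the Lewis acid; the substrate secures these through its vinylogous aryl ester with the largest acceptor coefficient at C4, through the seven-membered and palladium-reversible nature of O-allylation, through the ring that locks the enolate against rotation, and through its flat, unhindered carbonyl, which should bind aluminium better than the carbonyl of 5 next to a quaternary carbon. Regiochemistry is no issue with the symmetric donor, and CpPd(η3-C3H5) is used so that no dibenzylideneacetone competes for the Lewis acid.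

Step 3
Reactants: 5 cis-fused lactone
Product: 6 2-[(1R,2S)-2-(hydroxymethyl)-1,2-dimethyl-4-methylidenecyclopentyl]-5-methylphenol (aryl and CH2OH cis)
Conditions: LiAlH4, THF, 0 °C → reflux; aq potassium sodium tartrate
Reagents that add atoms: none
Why: Hydride reduction of an aryl ester: LiAlH4 cleaves the acyl–oxygen bond of the lactone and takes C6 down to the primary alcohol, the isolated 1,1-disubstituted alkene is inert to hydride, and both stereocentres are quaternary and cannot epimerise.

Step 4
Reactants: 6 phenol alcohol
Product: 7 [(1S,2R)-2-(2-methoxy-4-methylphenyl)-1,2-dimethyl-4-methylidenecyclopentyl]methanol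
Conditions: MeI, K2CO3, acetone, reflux
Reagents that add atoms: iodomethane, CI
Why: Williamson ether synthesis under pKa control: K2CO3 deprotonates only the phenol, so MeI caps the oxygen that would otherwise displace the later C6 leaving group with formation of a chroman, while the neopentyl alcohol stays free.

Step 5
Reactants: 7 aryl methyl ether alcohol
Product: 8 [(1S,2R)-2-(2-methoxy-4-methylphenyl)-1,2-dimethyl-4-methylidenecyclopentyl]methyl methanesulfonate
Conditions: MsCl, Et3N, CH2Cl2, 0 °C
Reagents that add atoms: methanesulfonyl chloride, CS(=O)(=O)Cl
Why: Standard O-sulfonylation of a primary alcohol: the reaction takes place at oxygen and is therefore not slowed by the neopentyl carbon, the alkene and the aryl ether are inert, and no stereocentre is touched.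

Step 6
Reactants: 8 alkene mesylate
Product: 10 [(1S,2R)-2-(2-methoxy-4-methylphenyl)-1,2-dimethyl-4-oxocyclopentyl]methyl methanesulfonate, via secondary ozonide 9 (not isolated)
Conditions: O3, CH2Cl2, −78 °C (Sudan Red 7B as end-point dye); PPh3, −78 °C → rt
Reagents that add atoms: ozone, [O-][O+]=O
Why: Ozonolysis with reductive work-up: the electron-rich 1,1-disubstituted alkene undergoes the 1,3-dipolar cycloaddition far faster than the anisole ring, the dye marks the end point so that excess ozone is avoided, PPh3 reduces ozonide 9 to the C4 ketone and formaldehyde, and the mesylate is inert to both reagents.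

Step 7
Reactants: 10 keto mesylate
Product: 11 (1R,4R,5S)-4-(2-methoxy-4-methylphenyl)-4,5-dimethylbicyclo[3.1.0]hexan-2-one (cyclopropane CH2 syn to aryl)
Conditions: KOt-Bu, THF–t-BuOH, 0 °C → rt
Reagents that add atoms: none
Why: Intramolecular enolate alkylation of a γ-sulfonyloxy ketone (3-exo-tet), the classical entry to bicyclo[3.1.0]hexan-2-ones: the C3 and C5 enolates equilibrate through t-BuOH and only the C5 enolate can reach C6, since the C3 enolate would have to close a strained four-membered ring and O-alkylation would give a bridgehead alkene, the geminal substitution at C1 favours closure despite the neopentyl electrophile, and C5 is set by C1 because the new ring can only be cis-fused on the face that carries C6.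

Step 8
Reactants: 11 cyclopropyl ketone
Product: 13 (1S,2R,5R)-2-(2-methoxy-4-methylphenyl)-1,2-dimethylbicyclo[3.1.0]hexane, via hydrazone 12 (not isolated)
Conditions: N2H4·H2O, KOH, diethylene glycol, 130 °C, then 195 °C
Reagents that add atoms: hydrazine hydrate, NN.O (its nitrogen atoms stay only in 12)
Why: Wolff–Kishner reduction in the Huang-Minlon form, well precedented for bicyclo[3.1.0]hexan-2-ones: the unhindered C4 ketone forms hydrazone 12 at 130 °C, KOH at 195 °C then expels N2, the medium stays basic so that the acid-labile cyclopropane and the aryl methyl ether survive, and C5 cannot epimerise because only the cis fusion is possible.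

Step 9
Reactants: 13 aryl methyl ether
Product: 14 2-[(1S,2R,5R)-1,2-dimethylbicyclo[3.1.0]hexan-2-yl]-5-methylphenol
Conditions: NaSEt, DMF, 140 °C; aq NH4Cl
Reagents that add atoms: none
Why: Nucleophilic (SN2) demethylation of an aryl methyl ether by ethanethiolate in a dipolar aprotic solvent: attack at the unhindered methyl carbon is not affected by the bulky ortho substituent, and the acid-free medium avoids the proton-induced opening of the cyclopropane by the neighbouring phenol that Lewis or Brønsted acidic reagents such as BBr3 would cause.

Step 10
Reactants: 14 phenol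
Product: 16 2,4-dibromo-6-[(1S,2R,5R)-1,2-dimethylbicyclo[3.1.0]hexan-2-yl]-3-methylphenol, via para-monobromide 15 (not isolated)
Conditions: NBS (2.05 equiv), MeCN, −10 °C → rt, dark
Reagents that add atoms: N-bromosuccinimide, O=C1CCC(=O)N1Br
Why: Phenol-directed electrophilic aromatic substitution: the first bromine should enter para to OH (15) and the second at the only free ortho position, between OH and CH3, as in the known double bromination of thymol and other 2-alkyl-5-methylphenols, while NBS leaves neutral succinimide instead of HBr so that the cyclopropane is not protonated, and darkness suppresses benzylic bromination.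

Compound list
1 | m-cresol (3-methylphenol) | Cc1cccc(O)c1 | starting material
2 | ethyl 2-methylacetoacetate (ethyl 2-methyl-3-oxobutanoate, racemic) | CCOC(=O)C(C)C(C)=O | starting material
3 | 3,4,7-trimethylcoumarin (3,4,7-trimethyl-2H-chromen-2-one) | Cc1ccc2c(C)c(C)c(=O)oc2c1 | intermediate
4 | 2-[(trimethylsilyl)methyl]allyl acetate | CC(=O)OCC(=C)C[Si](C)(C)C | starting material
5 | (3aS,9bS)-3a,7,9b-trimethyl-2-methylidene-2,3,3a,9b-tetrahydrocyclopenta[c]chromen-4(1H)-one | Cc1ccc2c(c1)OC(=O)[C@@]1(C)CC(=C)C[C@@]21C | intermediate
6 | 2-[(1R,2S)-2-(hydroxymethyl)-1,2-dimethyl-4-methylidenecyclopentyl]-5-methylphenol | Cc1ccc(c(O)c1)[C@]2(C)CC(=C)C[C@]2(C)CO | intermediate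
7 | [(1S,2R)-2-(2-methoxy-4-methylphenyl)-1,2-dimethyl-4-methylidenecyclopentyl]methanol | COc1cc(C)ccc1[C@]2(C)CC(=C)C[C@]2(C)CO | intermediate
8 | [(1S,2R)-2-(2-methoxy-4-methylphenyl)-1,2-dimethyl-4-methylidenecyclopentyl]methyl methanesulfonate | COc1cc(C)ccc1[C@]2(C)CC(=C)C[C@]2(C)COS(C)(=O)=O | intermediate
9 | secondary ozonide of 8 (spiro-1,2,4-trioxolane at C4, both epimers at the spiro carbon) | COc1cc(C)ccc1[C@]2(C)CC3(OCOO3)C[C@]2(C)COS(C)(=O)=O | intermediate
10 | [(1S,2R)-2-(2-methoxy-4-methylphenyl)-1,2-dimethyl-4-oxocyclopentyl]methyl methanesulfonate | COc1cc(C)ccc1[C@]2(C)CC(=O)C[C@]2(C)COS(C)(=O)=O | intermediate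
11 | (1R,4R,5S)-4-(2-methoxy-4-methylphenyl)-4,5-dimethylbicyclo[3.1.0]hexan-2-one | COc1cc(C)ccc1[C@]2(C)CC(=O)[C@@H]3C[C@@]32C | intermediate
12 | hydrazone of 11 (C=N geometry not defined) | COc1cc(C)ccc1[C@]2(C)CC(=NN)[C@@H]3C[C@@]32C | intermediate
13 | (1S,2R,5R)-2-(2-methoxy-4-methylphenyl)-1,2-dimethylbicyclo[3.1.0]hexane | COc1cc(C)ccc1[C@]2(C)CC[C@@H]3C[C@@]32C | intermediate
14 | 2-[(1S,2R,5R)-1,2-dimethylbicyclo[3.1.0]hexan-2-yl]-5-methylphenol | Cc1ccc(c(O)c1)[C@]2(C)CC[C@@H]3C[C@@]32C | intermediate
15 | 4-bromo-2-[(1S,2R,5R)-1,2-dimethylbicyclo[3.1.0]hexan-2-yl]-5-methylphenol | Cc1cc(O)c(cc1Br)[C@]2(C)CC[C@@H]3C[C@@]32C | intermediate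
16 | 2,4-dibromo-6-[(1S,2R,5R)-1,2-dimethylbicyclo[3.1.0]hexan-2-yl]-3-methylphenol | Cc1c(Br)cc([C@]2(C)CC[C@@H]3C[C@@]32C)c(O)c1Br | target

Total step count: 10. Longest linear sequence: 10 steps (1 → 16); 4 is used as bought.

Steps most likely to fail

Step 2. Four things may go wrong:
- Attack on a fully substituted β-carbon of a singly activated alkene may be slower than self-consumption of the donor by oligomerisation or protodesilylation.
- The basic trimethylenemethane carbon may take a proton from the C4-methyl group of the aluminium-bound coumarin, which would turn the annulation into plain allylation.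
- Aluminium may hold back acetate and stall desilylation.
- The ligand may distinguish the two faces poorly.

A pressure of about 10 kbar, a lever known for β,β-disubstituted enones in this cycloaddition, would be tried first.

The fallback uses known reactions only, sets out from 3 and comes back at 11. It builds the two quaternary carbons one at a time, by a sigmatropic shift and a carbene addition. i-Bu2AlH (CH2Cl2, −78 → 0 °C) opens 3 to (Z)-2-(4-hydroxy-3-methylbut-2-en-2-yl)-5-methylphenol F1. MeI/K2CO3 then gives (Z)-3-(2-methoxy-4-methylphenyl)-2-methylbut-2-en-1-ol F2. Johnson–Claisen rearrangement (MeC(OEt)3, cat. EtCO2H, 140 °C) creates C2 in racemic ethyl 3-(2-methoxy-4-methylphenyl)-3,4-dimethylpent-4-enoate F3. Preparative chromatography on a chiral stationary phase resolves this to ethyl (3R)-3-(2-methoxy-4-methylphenyl)-3,4-dimethylpent-4-enoate F4. LiOH gives (3R)-3-(2-methoxy-4-methylphenyl)-3,4-dimethylpent-4-enoic acid F5. (COCl)2 gives (3R)-3-(2-methoxy-4-methylphenyl)-3,4-dimethylpent-4-enoyl chloride F6, and excess CH2N2 gives (4R)-1-diazo-4-(2-methoxy-4-methylphenyl)-4,5-dimethylhex-5-en-2-one F7. Rh2(OAc)4 in CH2Cl2 then adds the carbene carbon (C5) across the isopropenyl group (C1=C6) to give 11. Little facial bias is expected, so (1S,4R,5R)-4-(2-methoxy-4-methylphenyl)-4,5-dimethylbicyclo[3.1.0]hexan-2-one F8, the diastereomer with the cyclopropane anti to the aryl group, has to be removed by chromatography.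

Step 8. Three things may go wrong:
- The three-membered ring may open when carbanionic character develops at C4 next to it during loss of N2.
- Azine formation may compete with the reduction.
- The ether may be partly cleaved at 195 °C.

The fallback sets out from 11 and comes back at 13. It removes the oxygen through an alkene rather than a hydrazone. KN(SiMe3)2 and PhNTf2 (THF, −78 °C) enolise only towards C3, because the bridgehead C5–H is not available. This gives (1R,4R,5S)-4-(2-methoxy-4-methylphenyl)-4,5-dimethylbicyclo[3.1.0]hex-2-en-2-yl trifluoromethanesulfonate F9. Pd(OAc)2/PPh3 with HCO2H and n-Bu3N (DMF, 60 °C) reduces it to (1S,4R,5S)-4-(2-methoxy-4-methylphenyl)-4,5-dimethylbicyclo[3.1.0]hex-2-ene F10. Diimide, generated from 2-nitrobenzenesulfonohydrazide and Et3N, saturates the alkene without hydrogenolysis of the vinylcyclopropane and gives 13.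

Step 10. Four things may go wrong:
- The second substitution may stay incomplete at the crowded position between OH and CH3.
- Over-oxidation to bromodienones may occur.
- Benzylic bromination may compete.
- Acid may build up and cause proton-induced opening of the cyclopropane with capture by the phenol oxygen.

The fallback sets out from 14 and comes back at 16. It separates the two substitutions and gives each its own reagent control. n-Bu4NBr3 (1 equiv, CH2Cl2–MeOH, CaCO3) should stop at the para stage, and 15 is isolated and purified. The hindered ortho position is then brominated with N-bromo-tert-butylamine, made from t-BuNH2 and Br2 in toluene at −70 °C. This is an ortho-selective phenol bromination that delivers bromine through a hydrogen bond to the OH group. It runs in excess amine, so all acid is bound. This fallback makes no compound outside the list (F0).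

Further compounds
F1 | step 2 | (Z)-2-(4-hydroxy-3-methylbut-2-en-2-yl)-5-methylphenol | Cc1ccc(c(O)c1)/C(C)=C(/C)CO
F2 | step 2 | (Z)-3-(2-methoxy-4-methylphenyl)-2-methylbut-2-en-1-ol | COc1cc(C)ccc1/C(C)=C(/C)CO
F3 | step 2 | racemic ethyl 3-(2-methoxy-4-methylphenyl)-3,4-dimethylpent-4-enoate | COc1cc(C)ccc1C(C)(C(C)=C)CC(=O)OCC
F4 | step 2 | ethyl (3R)-3-(2-methoxy-4-methylphenyl)-3,4-dimethylpent-4-enoate | COc1cc(C)ccc1[C@](C(C)=C)(C)CC(=O)OCC
F5 | step 2 | (3R)-3-(2-methoxy-4-methylphenyl)-3,4-dimethylpent-4-enoic acid | COc1cc(C)ccc1[C@](C(C)=C)(C)CC(=O)O
F6 | step 2 | (3R)-3-(2-methoxy-4-methylphenyl)-3,4-dimethylpent-4-enoyl chloride | COc1cc(C)ccc1[C@](C(C)=C)(C)CC(=O)Cl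
F7 | step 2 | (4R)-1-diazo-4-(2-methoxy-4-methylphenyl)-4,5-dimethylhex-5-en-2-one | COc1cc(C)ccc1[C@](C(C)=C)(C)CC(=O)C=[N+]=[N-]
F8 | step 2 | (1S,4R,5R)-4-(2-methoxy-4-methylphenyl)-4,5-dimethylbicyclo[3.1.0]hexan-2-one | COc1cc(C)ccc1[C@]2(C)CC(=O)[C@H]3C[C@]32C
F9 | step 8 | (1R,4R,5S)-4-(2-methoxy-4-methylphenyl)-4,5-dimethylbicyclo[3.1.0]hex-2-en-2-yl trifluoromethanesulfonate | COc1cc(C)ccc1[C@]2(C)C=C(OS(=O)(=O)C(F)(F)F)[C@@H]3C[C@@]32C
F10 | step 8 | (1S,4R,5S)-4-(2-methoxy-4-methylphenyl)-4,5-dimethylbicyclo[3.1.0]hex-2-ene | COc1cc(C)ccc1[C@]2(C)C=C[C@@H]3C[C@@]32C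
F0 | step 10 | none | none
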